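Remark on the chemistry (assumption): luteolin (1) is taken as a commercial starting material, so the flavone core is bought and every constructive step concerns the two C‑prenyl groups. The target has no stereocentre and no stereogenic double bond (each prenyl alkene carries two identical methyl groups).

## Analysis of the target

- Epimedokoreanin B (10) is a flavone. Ring A (C4a, C5–C8, C8a) is a phloroglucinol-type ring, ring C (O1, C2, C3, C4, C4a, C8a) is a γ‑pyrone, and ring B (C1'–C6') is a catechol.
- It carries hydroxyls at C5, C7, C3' and C4' and two 3‑methylbut‑2‑enyl (prenyl) groups, at C8 of ring A and at C5' of ring B.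
- The feature that drives the plan: each prenylated carbon is the ortho neighbour of a hydroxylated carbon (C8 next to C7–OH, C5' next to C4'–OH). O7 and O4' are also the two most acidic hydroxyls of the flavone, since both are vinylogous acids conjugated to the C4 carbonyl.
- There is nothing stereochemical to control; the whole difficulty is regiochemical. In ring A, C6 and C8 are both flanked by two oxygens and react alike towards electrophiles. In ring B, C2', C5' and C6' are all open.
- Direct Friedel–Crafts prenylation would therefore give mixtures of C‑ and O‑prenylated products.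
- The sensitive groups are the two o‑prenylphenol units and the catechol. Acid closes an o‑prenylphenol to a 2,2‑dimethylchroman, oxidants (iodine, quinones) give chromenes, hydrogenolysis saturates the prenyl alkenes, and the catechol is air-sensitive in base.
- The late steps must therefore be neutral or mildly basic, non-oxidising and non-reducing.

## Retrosynthetic reasoning

**10 ⇒ 9.** The O–acetyl bonds at O5 and O3' are cut. Acetates are chosen because they come off by ammonolysis at room temperature, which touches neither the prenyl alkenes nor the o‑prenylphenols. The forward step only has to free two phenols without acid.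

**9 ⇒ 5 (key disconnection).** Both aryl–CH2 bonds are cut at once, C8–C1'' and C5'–C1'''. Each C5 unit is reconnected through its tertiary carbon to the neighbouring oxygen (O7 and O4'), giving the bis(1,1‑dimethylallyl) ether 5. Cutting here, and not inside the flavone, keeps the whole C15 core as the purchasable compound 1. It also makes each C–C bond intramolecular from the oxygen next to it, so the position of each prenyl group is dictated by the ether oxygen rather than by the ring's nucleophilicity. The forward reaction is a double [3,3] shift that must choose C5' in ring B and C8 over C6 in ring A.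

**5 ⇒ 4.** The two terminal alkenes are traced back to terminal alkynes. Tertiary propargylic aryl ethers are far easier to make than tertiary allylic ones, and they do not rearrange at the temperatures of the intervening steps. The forward step is a semi-hydrogenation that must stop at the alkene.

**4 ⇒ 3.** The two acetyl groups on O5 and O3' are removed. In the forward direction they are put on the only two hydroxyls left free. On O5 the acetyl group is also a control element for the key step: it removes the chelate to the C4 carbonyl and shields C6.

**3 ⇒ 1 + 2.** The two O–C(tertiary) bonds at O7 and O4' are cut, giving luteolin 1 and two equivalents of the C5 chloride 2. The acidity order of 1 (O7–H > O4'–H > O3'–H > O5–H) matches the pattern needed: the two oxygens that must carry the C5 units are the two that are deprotonated first.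

## Alternatives that were turned down

**Alternative 1:** the textbook flavone assembly.
- Disconnection: C2–C3 and O1–C2 of ring C. Ketone A1 and aldehyde A2, each already prenylated and protected as methoxymethyl ethers, would be joined by Claisen–Schmidt condensation to chalcone A3. Oxidative cyclisation would give the protected flavone A4, and acid would remove the four acetals.
- Why turned down: it builds a core that can be bought. Each prenyl group has to be installed on its own fragment by a separate sequence. Four protecting groups are needed only to decide which ortho-oxygen of A3 closes ring C (otherwise 6‑ and 8‑prenyl flavones both form). The usual oxidative cyclisation with iodine attacks prenyl alkenes. The final acidic deprotection of A4 exposes two o‑prenylphenols to the conditions that close them to chromans. The count is above ten steps.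

**Alternative 2:** three-component construction of ring C.
- Disconnection: C4a–C4, C4–C3 and O1–C2. Iodophenol A5, carbon monoxide and arylalkyne A6 would be joined by a palladium-catalysed carbonylative Sonogashira coupling, followed by 6‑endo addition of the phenol to the ynone to give A4.
- Why turned down: the iodide in A5 sits between two oxygen substituents on an electron-rich ring, so oxidative addition and CO insertion would be slow. 5‑exo closure to an aurone competes with the 6‑endo mode. A5 and A6 each still need their own regiocontrolled prenylation and four to five steps. The convergent step therefore solves none of the real (prenyl) problems, and the acidic deprotection of A4 remains.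

**Alternative 3:** double cross-coupling.
- Disconnection: the same two aryl–CH2 bonds as in the chosen route, but made intermolecularly from diiodide A7 and a prenyl-tin or prenyl-boron reagent under palladium catalysis, giving A4.
- Why turned down: A7 cannot be reached by halogenating a protected flavone. Iodination of ring A goes cleanly to C8 only with both O5 and O7 alkylated, and a 3',4'-dialkoxyphenyl ring is halogenated at C6' (para to O3'), not at C5'. The C5' iodide would thus have to be carried in from the start through a de novo flavone synthesis. Allyl-metal couplings also scramble between prenyl and 1,1‑dimethylallyl products, and the ether protecting groups again end in an acidic deprotection.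

Key step: step 4

## Route

**Step 1**
Reactants: 1 luteolin (5,7,3',4'-tetrahydroxyflavone); 2 3-chloro-3-methylbut-1-yne
Product: 3 5,3'-dihydroxy-7,4'-bis(2-methylbut-3-yn-2-yloxy)flavone
Conditions: 2 (2.2 equiv), K2CO3 (2.2 equiv), KI (cat.), CuI (cat.), DMF, 45 °C, under argon
Reagents that add atoms: none
Why: Copper-catalysed propargylic etherification (substitution at the tertiary carbon through a copper acetylide) of phenoxides; with two equivalents of base only the two most acidic hydroxyls, O7–H and O4'–H, are ionised, while the chelated O5–H and the less acidic O3'–H should stay free.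

**Step 2**
Reactants: 3 5,3'-dihydroxy-7,4'-bis(2-methylbut-3-yn-2-yloxy)flavone
Product: 4 5,3'-diacetoxy-7,4'-bis(2-methylbut-3-yn-2-yloxy)flavone
Conditions: Ac2O (4 equiv), pyridine, DMAP (cat.), 50 °C
Reagents that add atoms: acetic anhydride, CC(=O)OC(C)=O
Why: DMAP-catalysed O-acylation of the two remaining phenols; the chelated 5‑OH needs the nucleophilic catalyst and mild warming, which the tertiary propargyl ethers tolerate because they rearrange only well above 120 °C.

**Step 3**
Reactants: 4 5,3'-diacetoxy-7,4'-bis(2-methylbut-3-yn-2-yloxy)flavone
Product: 5 5,3'-diacetoxy-7,4'-bis(2-methylbut-3-en-2-yloxy)flavone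
Conditions: H2 (1 atm), 5% Pd on CaCO3 poisoned with Pb(OAc)2 (Lindlar catalyst), quinoline, EtOAc, rt, stopped after uptake of 2 equiv H2
Reagents that add atoms: none
Why: Lindlar semi-hydrogenation of two terminal alkynes to terminal alkenes; the conjugated C2=C3 bond of the γ‑pyrone and the aryl acetates are inert on the poisoned catalyst, and room temperature is far below the onset of the Claisen shift.

**Step 4**
Reactants: 5 5,3'-diacetoxy-7,4'-bis(2-methylbut-3-en-2-yloxy)flavone
Product: 9 5,3'-diacetoxy-7,4'-dihydroxy-8,5'-bis(3-methylbut-2-enyl)flavone, via ring-B dienone 6 (not isolated), via ring-B phenol 7 (not isolated), via ring-A dienone 8 (not isolated)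
Conditions: o-xylene (degassed), 130 °C, under argon, base-washed glassware
Reagents that add atoms: none
Why: Two independent aromatic Claisen ([3,3]-sigmatropic) rearrangements of aryl 1,1‑dimethylallyl ethers: in each, the terminal CH2 of the allyl unit bonds to the ortho carbon through a six-membered chair-like transition state while the O–C(tertiary) bond breaks, so the C5 unit arrives inverted as a linear prenyl group, and the dienones 6 and 8 enolise to the phenols 7 and 9 (ring B is written first; the order is immaterial). The closest known reaction type is the ortho-Claisen rearrangement of 7‑(1,1‑dimethylallyloxy)coumarins and flavonoids and of catechol mono(1,1‑dimethylallyl) ethers in neutral solvents at 110–140 °C; here two such shifts are run in one flask. No ring is closed in the product; the only cyclic arrays are the two pericyclic transition states. No stereocentre remains, because the sp3 carbons C5' in 6 and C8 in 8 are erased on enolisation. In ring B the shift must go to C5' and not to C3'; this is secured because C3' carries the acetoxy group, so a shift onto it gives a dienone that cannot enolise and can only revert. In ring A the shift must go to C8 and not to C6: the shift to C8 gives dienone 8 with the C4a=C8a bond, and hence the γ‑pyrone of ring C, intact, whereas a shift to C6 has to localise double bonds at C4a=C5 and C8=C8a and break the pyrone conjugation, the same bond fixation that sends 7‑allyloxy-chromones, 7‑allyloxy-coumarins and 2‑naphthyl allyl ethers to the angular position. The 5‑acetoxy group should reinforce this, since it removes the O5–H···O4 chelate and the electron donation that would activate C6 and also shields C6 sterically. The geminal methyl groups lower the barrier so that 130 °C should suffice, and a neutral, non-nucleophilic medium keeps the acetates in place and avoids acid-catalysed chroman formation from the new o‑prenylphenols.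

**Step 5**
Reactants: 9 5,3'-diacetoxy-7,4'-dihydroxy-8,5'-bis(3-methylbut-2-enyl)flavone
Product: 10 epimedokoreanin B (5,7,3',4'-tetrahydroxy-8,5'-bis(3-methylbut-2-enyl)flavone)
Conditions: NH3 (7 M in MeOH), 0 °C to rt, under argon; evaporation
Reagents that add atoms: none
Why: Ammonolysis of the two aryl acetates (acyl transfer to ammonia); the conditions are non-acidic and non-oxidising, so the o‑prenylphenols should not cyclise and the catechol should survive under argon.

## Compound list

1 | luteolin (5,7,3',4'-tetrahydroxyflavone) | Oc1ccc(cc1O)-c1cc(=O)c2c(O)cc(O)cc2o1 | starting material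
2 | 3-chloro-3-methylbut-1-yne | CC(C)(Cl)C#C | starting material
3 | 5,3'-dihydroxy-7,4'-bis(2-methylbut-3-yn-2-yloxy)flavone | C#CC(C)(C)Oc1ccc(cc1O)-c1cc(=O)c2c(O)cc(OC(C)(C)C#C)cc2o1 | intermediate
4 | 5,3'-diacetoxy-7,4'-bis(2-methylbut-3-yn-2-yloxy)flavone | C#CC(C)(C)Oc1ccc(cc1OC(C)=O)-c1cc(=O)c2c(OC(C)=O)cc(OC(C)(C)C#C)cc2o1 | intermediate
5 | 5,3'-diacetoxy-7,4'-bis(2-methylbut-3-en-2-yloxy)flavone | C=CC(C)(C)Oc1ccc(cc1OC(C)=O)-c1cc(=O)c2c(OC(C)=O)cc(OC(C)(C)C=C)cc2o1 | intermediate
6 | ring-B dienone: ring B of 5 turned into the 4'-oxo cyclohexadienone with H and prenyl on C5' (racemic, transient); ring A ether unchanged | O=C1C(CC=C(C)C)C=C(C=C1OC(C)=O)-c1cc(=O)c2c(OC(C)=O)cc(OC(C)(C)C=C)cc2o1 | intermediate (not isolated)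
7 | ring-B phenol: 5,3'-diacetoxy-4'-hydroxy-5'-(3-methylbut-2-enyl)-7-(2-methylbut-3-en-2-yloxy)flavone | CC(C)=CCc1cc(cc(OC(C)=O)c1O)-c1cc(=O)c2c(OC(C)=O)cc(OC(C)(C)C=C)cc2o1 | intermediate (not isolated)
8 | ring-A dienone: 5-acetoxy-2-[3-acetoxy-4-hydroxy-5-(3-methylbut-2-enyl)phenyl]-8-(3-methylbut-2-enyl)-8H-chromene-4,7-dione (racemic, transient) | CC(C)=CCC1C(=O)C=C(OC(C)=O)C2=C1OC(=CC2=O)c1cc(CC=C(C)C)c(O)c(OC(C)=O)c1 | intermediate (not isolated)
9 | 5,3'-diacetoxy-7,4'-dihydroxy-8,5'-bis(3-methylbut-2-enyl)flavone | CC(C)=CCc1cc(cc(OC(C)=O)c1O)-c1cc(=O)c2c(OC(C)=O)cc(O)c(CC=C(C)C)c2o1 | intermediate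
10 | epimedokoreanin B | CC(C)=CCc1cc(-c2cc(=O)c3c(O)cc(O)c(CC=C(C)C)c3o2)cc(O)c1O | target

## Step count and risk

Total step count: 5. Longest linear sequence: 5 steps (1 → 3 → 4 → 5 → 9 → 10).

**Step 4 (key step).**
- What may go wrong: the C5 unit of ring A may migrate partly to C6 instead of C8. The tertiary allyl ethers may also lose isoprene by ionisation before they rearrange, or the new o‑prenylphenols may close to chromans if traces of acid are present.
- Fallback (sets out from 1, comes back at 10): the ring-A prenyl group is delivered from O5 by a para-Claisen–Cope sequence, for which C6 is only a way station, and ring B is treated separately.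
  - Luteolin 1 is acetylated with about three equivalents of acetic anhydride in pyridine at 0 °C, which leaves the chelated 5‑OH free, to give 7,3',4'-triacetoxy-5-hydroxyflavone F1.
  - Mitsunobu etherification of F1 with 3‑methylbut‑2‑en‑1‑ol, PPh3 and diisopropyl azodicarboxylate gives 7,3',4'-triacetoxy-5-(3-methylbut-2-enyloxy)flavone F2.
  - Heating F2 with catalytic Eu(fod)3 (fod = 6,6,7,7,8,8,8‑heptafluoro‑2,2‑dimethyloctane‑3,5‑dionate) and NaHCO3 in chlorobenzene at 85 °C should move the prenyl group from O5 via C6 to C8 by [3,3] then [3,3], giving 7,3',4'-triacetoxy-5-hydroxy-8-(3-methylbut-2-enyl)flavone F3.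
  - Ammonolysis gives 8‑prenylluteolin F4.
  - F4 is treated with one equivalent of 2, excess K2CO3, and catalytic CuI and KI in DMF at room temperature. The 7‑oxygen is now flanked by the prenyl group, so the bulky tertiary electrophile should take the unhindered and more nucleophilic 4'‑phenoxide, giving 5,7,3'-trihydroxy-4'-(2-methylbut-3-yn-2-yloxy)-8-(3-methylbut-2-enyl)flavone F5.
  - Lindlar semi-hydrogenation gives 5,7,3'-trihydroxy-4'-(2-methylbut-3-en-2-yloxy)-8-(3-methylbut-2-enyl)flavone F6.
  - Heating F6 in o‑xylene at 130 °C should effect the single ortho-Claisen shift to C5' and give 10 directly.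

**Step 1.**
- What may go wrong: incomplete discrimination between O4' and O3' in the catechol, and over-alkylation to a tris-ether, because the acidity gap between the second and third hydroxyl is smaller than that between the first and second.
- Fallback (sets out from 1, comes back at 4): the selectivity is taken from ester lability instead of phenol acidity.
  - Luteolin 1 is peracetylated (acetic anhydride, pyridine, DMAP, 60 °C) to 5,7,3',4'-tetraacetoxyflavone F7.
  - F7 is heated with 2, K2CO3, KI and catalytic CuI in dry acetone. Carbonate cleaves only the acetates of the two best phenoxide leaving groups, O7 and then O4', and each liberated phenoxide is etherified in situ, so the 5‑ and 3'‑acetates stay and 4 should be reached without passing through 3.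

**Step 3.**
- What may go wrong: over-reduction of the terminal alkenes to saturated tert-pentyl ethers, or a stall at the mono-alkyne stage; neither by-product can rearrange.
- Fallback (sets out from 1, comes back at 5): the alkyne stage is avoided altogether.
  - Luteolin 1 is O‑allylated with commercial tert-butyl 2‑methylbut‑3‑en‑2‑yl carbonate and catalytic Pd(PPh3)4 in THF at 0 °C. This decarboxylative Tsuji–Trost etherification should give the branched tertiary ethers under kinetic control at the two most acidic phenols, that is 5,3'-dihydroxy-7,4'-bis(2-methylbut-3-en-2-yloxy)flavone F8.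
  - Acetylation of F8 at room temperature (acetic anhydride, pyridine, DMAP) then gives 5.

## Further compounds

F1 | step 4 | 7,3',4'-triacetoxy-5-hydroxyflavone | CC(=O)Oc1ccc(cc1OC(C)=O)-c1cc(=O)c2c(O)cc(OC(C)=O)cc2o1
F2 | step 4 | 7,3',4'-triacetoxy-5-(3-methylbut-2-enyloxy)flavone | CC(C)=CCOc1cc(OC(C)=O)cc2oc(cc(=O)c12)-c1ccc(OC(C)=O)c(OC(C)=O)c1
F3 | step 4 | 7,3',4'-triacetoxy-5-hydroxy-8-(3-methylbut-2-enyl)flavone | CC(C)=CCc1c(OC(C)=O)cc(O)c2c1oc(cc2=O)-c1ccc(OC(C)=O)c(OC(C)=O)c1
F4 | step 4 | 8-prenylluteolin (5,7,3',4'-tetrahydroxy-8-(3-methylbut-2-enyl)flavone) | CC(C)=CCc1c(O)cc(O)c2c1oc(cc2=O)-c1ccc(O)c(O)c1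
F5 | step 4 | 5,7,3'-trihydroxy-4'-(2-methylbut-3-yn-2-yloxy)-8-(3-methylbut-2-enyl)flavone | CC(C)=CCc1c(O)cc(O)c2c1oc(cc2=O)-c1ccc(OC(C)(C)C#C)c(O)c1
F6 | step 4 | 5,7,3'-trihydroxy-4'-(2-methylbut-3-en-2-yloxy)-8-(3-methylbut-2-enyl)flavone | CC(C)=CCc1c(O)cc(O)c2c1oc(cc2=O)-c1ccc(OC(C)(C)C=C)c(O)c1
F7 | step 1 | 5,7,3',4'-tetraacetoxyflavone | CC(=O)Oc1ccc(cc1OC(C)=O)-c1cc(=O)c2c(OC(C)=O)cc(OC(C)=O)cc2o1
F8 | step 3 | 5,3'-dihydroxy-7,4'-bis(2-methylbut-3-en-2-yloxy)flavone | C=CC(C)(C)Oc1ccc(cc1O)-c1cc(=O)c2c(O)cc(OC(C)(C)C=C)cc2o1
A1 | alternative 1 | 1-[2-hydroxy-4,6-bis(methoxymethoxy)-3-(3-methylbut-2-enyl)phenyl]ethanone | CC(=O)c1c(O)c(CC=C(C)C)c(OCOC)cc1OCOC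
A2 | alternative 1 | 3,4-bis(methoxymethoxy)-5-(3-methylbut-2-enyl)benzaldehyde | O=Cc1cc(CC=C(C)C)c(OCOC)c(OCOC)c1
A3 | alternative 1 | (E)-1-[2-hydroxy-4,6-bis(methoxymethoxy)-3-(3-methylbut-2-enyl)phenyl]-3-[3,4-bis(methoxymethoxy)-5-(3-methylbut-2-enyl)phenyl]prop-2-en-1-one | COCOc1cc(OCOC)c(C(=O)/C=C/c2cc(CC=C(C)C)c(OCOC)c(OCOC)c2)c(O)c1CC=C(C)C
A4 | alternative 1 | 5,7,3',4'-tetrakis(methoxymethoxy)-8,5'-bis(3-methylbut-2-enyl)flavone | COCOc1cc(OCOC)c2c(c1CC=C(C)C)oc(cc2=O)-c1cc(CC=C(C)C)c(OCOC)c(OCOC)c1
A5 | alternative 2 | 2-iodo-3,5-bis(methoxymethoxy)-6-(3-methylbut-2-enyl)phenol | Oc1c(I)c(OCOC)cc(OCOC)c1CC=C(C)C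
A6 | alternative 2 | 5-ethynyl-1,2-bis(methoxymethoxy)-3-(3-methylbut-2-enyl)benzene | C#Cc1cc(CC=C(C)C)c(OCOC)c(OCOC)c1
A7 | alternative 3 | 8,5'-diiodo-5,7,3',4'-tetrakis(methoxymethoxy)flavone | COCOc1cc(OCOC)c2c(c1I)oc(cc2=O)-c1cc(I)c(OCOC)c(OCOC)c1
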